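**Plan** (primed locants = dihydropyranone ring)
1. Retrosynthesis first restores the C5 methyl ether, then cuts the dihydropyranone at O1'–C6' (cyclodehydration) and C5'–C6' (aldol), leaving a chromone aldehyde and (4S)-4-silyloxypentan-2-one.
2. The chromone is cut at C8a–O1, C4a–C4 and O1–C2. Its ring oxygen (on C8a) and its acyl carbon C4 (on C4a) are ortho neighbours lying directly beside the C5 oxygen. This 1,2,3-pattern is what a carboxylate oxygen and then its acyl group leave when they add across a 3-methoxybenzyne, so the partners are an ortho-silylaryl triflate and but-2-ynoic acid.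
3. Forward: the arene and its three-carbon side chain are built from 4-hydroxy-2,6-dimethoxybenzaldehyde and the symmetric phenol is converted to the silyl triflate. The aryne step closes the chromone pyranone ring first, the dihydropyranone ring is closed second, and the C5 methyl ether is cleaved last.
4. Stereochemistry: the side-chain centre (R) comes from asymmetric hydrogenation of an (E)-α-methylcinnamic acid with Ru(OAc)2[(R)-BINAP]; the pyranone centre (S) comes from (2S,4S)-pentane-2,4-diol and is never broken.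

Key step: step 9

Assumption: Ru(OAc)2[(R)-BINAP] is taken to give the (2R)-acid from the E-acid, by analogy with tiglic and α-methylcinnamic acid; if the 2,6-dimethoxyaryl group reverses the sense, the (S)-ligand is used with no other change.

**Step 1**
Reactants: 1 4-hydroxy-2,6-dimethoxybenzaldehyde
Product: 2 4-[(tert-butyldimethylsilyl)oxy]-2,6-dimethoxybenzaldehyde
Conditions: TBSCl, imidazole, DMF, 0 °C to rt
Reagents that add atoms: tert-butyldimethylsilyl chloride, CC(C)(C)[Si](C)(C)Cl
Why: Imidazole-promoted silylation of the phenol, which keeps the aldehyde from being deactivated as a phenoxide (vinylogous carboxylate) under the basic olefination that follows.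

**Step 2**
Reactants: 2 4-[(tert-butyldimethylsilyl)oxy]-2,6-dimethoxybenzaldehyde; 3 triethyl 2-phosphonopropionate
Product: 5 ethyl (2E)-3-{4-[(tert-butyldimethylsilyl)oxy]-2,6-dimethoxyphenyl}-2-methylprop-2-enoate, via sodium phosphonate carbanion 4 (not isolated)
Conditions: NaH, THF, 0 °C to rt
Reagents that add atoms: none
Why: Horner–Wadsworth–Emmons olefination, in which the α-methyl phosphonate anion should give the trisubstituted E-enoate; any Z isomer can be removed by crystallisation of acid 6.

**Step 3**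
Reactants: 5 ethyl (2E)-3-{4-[(tert-butyldimethylsilyl)oxy]-2,6-dimethoxyphenyl}-2-methylprop-2-enoate
Product: 6 (2E)-3-(4-hydroxy-2,6-dimethoxyphenyl)-2-methylprop-2-enoic acid
Conditions: KOH, EtOH–H2O, 80 °C; then aq. HCl to pH 2
Reagents that add atoms: potassium hydroxide, [K+].[OH-]
Why: Saponification of the ester, in which hydroxide also cleaves the aryl silyl ether, so the free acid needed for the hydrogenation and the free phenol are released in one operation.

**Step 4**
Reactants: 6 (2E)-3-(4-hydroxy-2,6-dimethoxyphenyl)-2-methylprop-2-enoic acid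
Product: 7 (2R)-3-(4-hydroxy-2,6-dimethoxyphenyl)-2-methylpropanoic acid
Conditions: Ru(OAc)2[(R)-BINAP] (1 mol %), H2 (4 atm), MeOH, rt
Reagents that add atoms: none
Why: Noyori asymmetric hydrogenation of an α,β-unsaturated carboxylic acid, in which the carboxylate binds to the divalent ruthenium–BINAP centre and hydrogen is delivered to one face of the E-alkene, setting C2 as R under ligand control.

**Step 5**
Reactants: 7 (2R)-3-(4-hydroxy-2,6-dimethoxyphenyl)-2-methylpropanoic acid
Product: 8 4-[(2R)-3-hydroxy-2-methylpropyl]-3,5-dimethoxyphenol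
Conditions: LiAlH4, THF, 0 °C to reflux; aqueous work-up at pH 4
Reagents that add atoms: none
Why: Hydride reduction of the carboxylic acid to the primary alcohol, which does not enolise the α-centre, so the R configuration is carried through.

**Step 6**
Reactants: 8 4-[(2R)-3-hydroxy-2-methylpropyl]-3,5-dimethoxyphenol
Product: 9 2-bromo-4-[(2R)-3-hydroxy-2-methylpropyl]-3,5-dimethoxyphenol
Conditions: NBS (1.0 equiv), MeCN, −20 °C
Reagents that add atoms: N-bromosuccinimide, O=C1CCC(=O)N1Br
Why: Electrophilic aromatic bromination, in which the two free ring positions are equivalent and both ortho to the hydroxyl group, so one equivalent of NBS at low temperature should give a single monobromide.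

**Step 7**
Reactants: 9 2-bromo-4-[(2R)-3-hydroxy-2-methylpropyl]-3,5-dimethoxyphenol
Product: 13 4-[(2R)-3-hydroxy-2-methylpropyl]-3,5-dimethoxy-2-(trimethylsilyl)phenyl trifluoromethanesulfonate, via bis(trimethylsilyl) ether 10 (not isolated), via lithium silylphenoxide 11 (not isolated), via silyl ether triflate 12 (not isolated)
Conditions: HMDS, THF, 70 °C, evaporate; n-BuLi (1.1 equiv), THF, −78 °C; Tf2O, −78 °C; aq. citric acid–MeOH, 0 °C
Reagents that add atoms: hexamethyldisilazane, C[Si](C)(C)N[Si](C)(C)C; trifluoromethanesulfonic anhydride, O=S(=O)(OS(=O)(=O)C(F)(F)F)C(F)(F)F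
Why: Silylation of both hydroxyl groups, bromine–lithium exchange and 1,3 O-to-C silyl migration (retro-Brook rearrangement) should place the trimethylsilyl group on the carbon next to the phenoxide, which Tf2O traps; the labile primary silyl ether is then hydrolysed by mild acid that leaves the aryl–silicon bond intact.

**Step 8**
Reactants: 13 4-[(2R)-3-hydroxy-2-methylpropyl]-3,5-dimethoxy-2-(trimethylsilyl)phenyl trifluoromethanesulfonate
Product: 14 4-[(2R)-3-acetoxy-2-methylpropyl]-3,5-dimethoxy-2-(trimethylsilyl)phenyl trifluoromethanesulfonate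
Conditions: Ac2O, pyridine, DMAP (cat.), CH2Cl2, 0 °C to rt
Reagents that add atoms: acetic anhydride, CC(=O)OC(C)=O
Why: DMAP-catalysed acetylation of the primary alcohol, which must be masked because a free alcohol would add to the aryne; neither the aryl triflate nor the arylsilane reacts with the anhydride.

**Step 9**
Reactants: 14 4-[(2R)-3-acetoxy-2-methylpropyl]-3,5-dimethoxy-2-(trimethylsilyl)phenyl trifluoromethanesulfonate; 15 but-2-ynoic acid (1.5 equiv)
Product: 18 (2R)-3-(5,7-dimethoxy-2-methyl-4-oxo-4H-chromen-6-yl)-2-methylpropyl acetate, via aryne 16 (not isolated), via ortho-hydroxyaryl ynone 17 (not isolated)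
Conditions: CsF (4 equiv), THF, 125 °C, sealed tube
Reagents that add atoms: none
Why: Fluoride attacks silicon and expels triflate to give aryne 16; the carboxylate of 15 adds through oxygen to the aryne carbon remote from the flanking methoxy group (future C8a), the aryl anion left beside that methoxy group (future C4a) attacks the ester carbonyl through a four-membered alkoxide, and its collapse gives the ortho-acylphenoxide 17, a net insertion of the aryne into the acyl C–O bond that forms C8a–O1 and C4a–C4. The closest known reaction type is the CsF-mediated insertion of arynes into the C–O bond of carboxylic acids to give ortho-hydroxyaryl ketones, which with α,β-unsaturated and arylpropiolic acids is known to continue in the same flask by oxa-Michael closure to chromanones and flavones. The pyranone ring then closes by 6-endo-dig conjugate addition of the phenoxide to the ynone β-carbon (O1–C2), preferred over 5-exo-dig attack at the α-carbon because only the former is a Michael addition. No stereocentre is formed and the side-chain centre, remote from all reacting atoms, is untouched. The step needs regiocontrol in the aryne addition: the inductively withdrawing methoxy group beside the triple bond makes the distal carbon the electrophilic one and stabilises the adjacent anion, and because phenol 8 is symmetric either ortho position leads to the same 6-alkyl-5,7-dimethoxy pattern. Acyl transfer must also outrun protonation of the aryl anion, which the excess of CsF (acid present as carboxylate) and the high temperature should favour.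

**Step 10**
Reactants: 18 (2R)-3-(5,7-dimethoxy-2-methyl-4-oxo-4H-chromen-6-yl)-2-methylpropyl acetate
Product: 19 6-[(2R)-3-hydroxy-2-methylpropyl]-5,7-dimethoxy-2-methyl-4H-chromen-4-one
Conditions: K2CO3 (0.2 equiv), MeOH, 0 °C to rt
Reagents that add atoms: none
Why: Base-catalysed transesterification (methanolysis) of the acetate; catalytic carbonate at or below room temperature should not open the 2-methylchromone.

**Step 11**
Reactants: 19 6-[(2R)-3-hydroxy-2-methylpropyl]-5,7-dimethoxy-2-methyl-4H-chromen-4-one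
Product: 20 (2R)-3-(5,7-dimethoxy-2-methyl-4-oxo-4H-chromen-6-yl)-2-methylpropanal
Conditions: Dess–Martin periodinane, pyridine, CH2Cl2, 0 °C to rt; used crude
Reagents that add atoms: none
Why: Dess–Martin oxidation of the primary alcohol stops at the aldehyde under buffered, non-enolising conditions, so the α-stereocentre should be kept if the aldehyde is used at once.

**Step 12**
Reactants: 21 (2S,4S)-pentane-2,4-diol (2 equiv)
Product: 22 (2S,4S)-4-[(tert-butyldimethylsilyl)oxy]pentan-2-ol
Conditions: TBSCl (1.0 equiv), imidazole, CH2Cl2, 0 °C to rt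
Reagents that add atoms: tert-butyldimethylsilyl chloride, CC(C)(C)[Si](C)(C)Cl
Why: Silylation of one hydroxyl of a diol whose two hydroxyl groups are equivalent by symmetry, so only one monosilyl ether can form; the excess diol suppresses bis-silylation and is washed out with water.

**Step 13**
Reactants: 22 (2S,4S)-4-[(tert-butyldimethylsilyl)oxy]pentan-2-ol
Product: 23 (4S)-4-[(tert-butyldimethylsilyl)oxy]pentan-2-one
Conditions: Dess–Martin periodinane, pyridine, CH2Cl2, rt
Reagents that add atoms: none
Why: Dess–Martin oxidation of the secondary alcohol to the methyl ketone; the silyloxy-bearing centre is not touched and the buffered medium avoids β-elimination.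

**Step 14**
Reactants: 23 (4S)-4-[(tert-butyldimethylsilyl)oxy]pentan-2-one (1.5 equiv); 20 (2R)-3-(5,7-dimethoxy-2-methyl-4-oxo-4H-chromen-6-yl)-2-methylpropanal
Product: 25 6-[(2R,7S)-7-[(tert-butyldimethylsilyl)oxy]-3-hydroxy-2-methyl-5-oxooctyl]-5,7-dimethoxy-2-methyl-4H-chromen-4-one (both C3 epimers), via lithium enolate 24 (not isolated)
Conditions: LiN(i-Pr)2 (1.4 equiv), THF, −78 °C; then 20, −78 °C; AcOH quench at −78 °C
Reagents that add atoms: none
Why: Aldol addition of the kinetic lithium enolate, formed at the methyl group with the ketone in slight excess over base, to the aldehyde, which is far more electrophilic than the chromone; the new carbinol centre forms as a mixture that the next step erases.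

**Step 15**
Reactants: 25 6-[(2R,7S)-7-[(tert-butyldimethylsilyl)oxy]-3-hydroxy-2-methyl-5-oxooctyl]-5,7-dimethoxy-2-methyl-4H-chromen-4-one
Product: 26 6-[(2R,7S)-7-[(tert-butyldimethylsilyl)oxy]-2-methyl-3,5-dioxooctyl]-5,7-dimethoxy-2-methyl-4H-chromen-4-one
Conditions: Dess–Martin periodinane (1.5 equiv), pyridine, CH2Cl2, 0 °C to rt
Reagents that add atoms: none
Why: Dess–Martin oxidation of the β-hydroxy ketone to the β-diketone removes the uncontrolled carbinol centre; the product should rest as the enol between the two carbonyls, which shields C2 from epimerisation.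

**Step 16**
Reactants: 26 6-[(2R,7S)-7-[(tert-butyldimethylsilyl)oxy]-2-methyl-3,5-dioxooctyl]-5,7-dimethoxy-2-methyl-4H-chromen-4-one
Product: 28 5,7-dimethoxy-2-methyl-6-{(2R)-2-[(2S)-2-methyl-4-oxo-3,4-dihydro-2H-pyran-6-yl]propyl}-4H-chromen-4-one, via hydroxy diketone 27 (not isolated)
Conditions: TsOH·H2O, CH2Cl2, rt
Reagents that add atoms: none
Why: Acid cleaves the silyl ether and the freed hydroxyl adds to the distal carbonyl (6-exo-trig hemiketal formation), followed by dehydration to the vinylogous ester, the standard cyclodehydration of δ-hydroxy-β-diketones to 2,3-dihydro-4H-pyran-4-ones; the C–O bond at the oxygen-bearing centre is never broken, so it stays S.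

**Step 17**
Reactants: 28 5,7-dimethoxy-2-methyl-6-{(2R)-2-[(2S)-2-methyl-4-oxo-3,4-dihydro-2H-pyran-6-yl]propyl}-4H-chromen-4-one
Product: 29 5-hydroxy-7-methoxy-2-methyl-6-{(2R)-2-[(2S)-2-methyl-4-oxo-3,4-dihydro-2H-pyran-6-yl]propyl}-4H-chromen-4-one (CNP0231471.1)
Conditions: BCl3 (2 equiv), CH2Cl2, −78 to 0 °C; then H2O
Reagents that add atoms: none
Why: Chelation-controlled Lewis acid ether cleavage, in which BCl3 binds between the C4 carbonyl and the peri C5 methoxy oxygen and chloride removes that methyl group only; the C7 methoxy group cannot chelate and the vinylogous ester has no comparably activated alkyl–oxygen bond.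

**Compound list**
1 | 4-hydroxy-2,6-dimethoxybenzaldehyde | COc1cc(O)cc(OC)c1C=O | starting material
2 | 4-[(tert-butyldimethylsilyl)oxy]-2,6-dimethoxybenzaldehyde | COc1cc(O[Si](C)(C)C(C)(C)C)cc(OC)c1C=O | intermediate
3 | triethyl 2-phosphonopropionate | CCOC(=O)C(C)P(=O)(OCC)OCC | starting material
4 | sodium 2-(diethoxyphosphoryl)-1-ethoxy-1-oxopropan-2-ide | [Na+].CCOC(=O)[C-](C)P(=O)(OCC)OCC | intermediate (not isolated)
5 | ethyl (2E)-3-{4-[(tert-butyldimethylsilyl)oxy]-2,6-dimethoxyphenyl}-2-methylprop-2-enoate | CCOC(=O)/C(C)=C/c1c(OC)cc(O[Si](C)(C)C(C)(C)C)cc1OC | intermediate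
6 | (2E)-3-(4-hydroxy-2,6-dimethoxyphenyl)-2-methylprop-2-enoic acid | OC(=O)/C(C)=C/c1c(OC)cc(O)cc1OC | intermediate
7 | (2R)-3-(4-hydroxy-2,6-dimethoxyphenyl)-2-methylpropanoic acid | COc1cc(O)cc(OC)c1C[C@@H](C)C(=O)O | intermediate
8 | 4-[(2R)-3-hydroxy-2-methylpropyl]-3,5-dimethoxyphenol | COc1cc(O)cc(OC)c1C[C@@H](C)CO | intermediate
9 | 2-bromo-4-[(2R)-3-hydroxy-2-methylpropyl]-3,5-dimethoxyphenol | COc1cc(O)c(Br)c(OC)c1C[C@@H](C)CO | intermediate
10 | {2-bromo-3,5-dimethoxy-4-[(2R)-2-methyl-3-(trimethylsilyloxy)propyl]phenoxy}trimethylsilane | COc1cc(O[Si](C)(C)C)c(Br)c(OC)c1C[C@@H](C)CO[Si](C)(C)C | intermediate (not isolated)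
11 | lithium 3,5-dimethoxy-4-[(2R)-2-methyl-3-(trimethylsilyloxy)propyl]-2-(trimethylsilyl)phenoxide | [Li+].COc1cc([O-])c([Si](C)(C)C)c(OC)c1C[C@@H](C)CO[Si](C)(C)C | intermediate (not isolated)
12 | 3,5-dimethoxy-4-[(2R)-2-methyl-3-(trimethylsilyloxy)propyl]-2-(trimethylsilyl)phenyl trifluoromethanesulfonate | COc1cc(OS(=O)(=O)C(F)(F)F)c([Si](C)(C)C)c(OC)c1C[C@@H](C)CO[Si](C)(C)C | intermediate (not isolated)
13 | 4-[(2R)-3-hydroxy-2-methylpropyl]-3,5-dimethoxy-2-(trimethylsilyl)phenyl trifluoromethanesulfonate | COc1cc(OS(=O)(=O)C(F)(F)F)c([Si](C)(C)C)c(OC)c1C[C@@H](C)CO | intermediate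
14 | 4-[(2R)-3-acetoxy-2-methylpropyl]-3,5-dimethoxy-2-(trimethylsilyl)phenyl trifluoromethanesulfonate | COc1cc(OS(=O)(=O)C(F)(F)F)c([Si](C)(C)C)c(OC)c1C[C@@H](C)COC(C)=O | intermediate
15 | but-2-ynoic acid | CC#CC(=O)O | starting material
16 | 4-[(2R)-3-acetoxy-2-methylpropyl]-3,5-dimethoxybenzyne (1,2-didehydro, numbered as in 14) | COC1=C(C[C@@H](C)COC(C)=O)C(OC)=CC#C1 | intermediate (not isolated)
17 | (2R)-3-[3-(but-2-ynoyl)-4-hydroxy-2,6-dimethoxyphenyl]-2-methylpropyl acetate | COc1cc(O)c(C(=O)C#CC)c(OC)c1C[C@@H](C)COC(C)=O | intermediate (not isolated)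
18 | (2R)-3-(5,7-dimethoxy-2-methyl-4-oxo-4H-chromen-6-yl)-2-methylpropyl acetate | COc1cc2oc(C)cc(=O)c2c(OC)c1C[C@@H](C)COC(C)=O | intermediate
19 | 6-[(2R)-3-hydroxy-2-methylpropyl]-5,7-dimethoxy-2-methyl-4H-chromen-4-one | COc1cc2oc(C)cc(=O)c2c(OC)c1C[C@@H](C)CO | intermediate
20 | (2R)-3-(5,7-dimethoxy-2-methyl-4-oxo-4H-chromen-6-yl)-2-methylpropanal | COc1cc2oc(C)cc(=O)c2c(OC)c1C[C@@H](C)C=O | intermediate
21 | (2S,4S)-pentane-2,4-diol | C[C@H](O)C[C@H](C)O | starting material
22 | (2S,4S)-4-[(tert-butyldimethylsilyl)oxy]pentan-2-ol | C[C@H](O)C[C@H](C)O[Si](C)(C)C(C)(C)C | intermediate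
23 | (4S)-4-[(tert-butyldimethylsilyl)oxy]pentan-2-one | CC(=O)C[C@H](C)O[Si](C)(C)C(C)(C)C | intermediate
24 | lithium (4S)-4-[(tert-butyldimethylsilyl)oxy]pent-1-en-2-olate | [Li+].C=C([O-])C[C@H](C)O[Si](C)(C)C(C)(C)C | intermediate (not isolated)
25 | 6-[(2R,7S)-7-[(tert-butyldimethylsilyl)oxy]-3-hydroxy-2-methyl-5-oxooctyl]-5,7-dimethoxy-2-methyl-4H-chromen-4-one (C3 epimers) | COc1cc2oc(C)cc(=O)c2c(OC)c1C[C@@H](C)C(O)CC(=O)C[C@H](C)O[Si](C)(C)C(C)(C)C | intermediate
26 | 6-[(2R,7S)-7-[(tert-butyldimethylsilyl)oxy]-2-methyl-3,5-dioxooctyl]-5,7-dimethoxy-2-methyl-4H-chromen-4-one | COc1cc2oc(C)cc(=O)c2c(OC)c1C[C@@H](C)C(=O)CC(=O)C[C@H](C)O[Si](C)(C)C(C)(C)C | intermediate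
27 | 6-[(2R,7S)-7-hydroxy-2-methyl-3,5-dioxooctyl]-5,7-dimethoxy-2-methyl-4H-chromen-4-one | COc1cc2oc(C)cc(=O)c2c(OC)c1C[C@@H](C)C(=O)CC(=O)C[C@H](C)O | intermediate (not isolated)
28 | 5,7-dimethoxy-2-methyl-6-{(2R)-2-[(2S)-2-methyl-4-oxo-3,4-dihydro-2H-pyran-6-yl]propyl}-4H-chromen-4-one | COc1cc2oc(C)cc(=O)c2c(OC)c1C[C@@H](C)C1=CC(=O)C[C@H](C)O1 | intermediate
29 | 5-hydroxy-7-methoxy-2-methyl-6-{(2R)-2-[(2S)-2-methyl-4-oxo-3,4-dihydro-2H-pyran-6-yl]propyl}-4H-chromen-4-one | COc1cc2oc(C)cc(=O)c2c(O)c1C[C@@H](C)C1=CC(=O)C[C@H](C)O1 | target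

**Step count**
Total: 17 steps. Longest linear sequence: 15 steps (steps 1–11 and 14–17); steps 12–13 are a two-step side branch.

**Steps most likely to fail**

1. Step 9 (aryne insertion and ring closure). The aryl anion may be protonated before the acyl group is transferred, so that only O-arylation occurs. The ynoate may also be consumed by conjugate addition of fluoride or carboxylate, or the regiocontrol may erode on the crowded aryne. The fallback leaves the route at 8 and rejoins it at 18. Heating 8 with Ac2O and BF3·OEt2 acetylates the side-chain alcohol and, by Friedel–Crafts/Fries C-acetylation ortho to the phenol, should give (2R)-3-(3-acetyl-4-hydroxy-2,6-dimethoxyphenyl)-2-methylpropyl acetate F1. Condensation with N,N-dimethylacetamide dimethyl acetal in toluene at 100 °C should give the enaminone (2R)-3-{3-[(2E)-3-(dimethylamino)but-2-enoyl]-4-hydroxy-2,6-dimethoxyphenyl}-2-methylpropyl acetate F2. Warming this in AcOH closes the pyranone with loss of dimethylamine to give 18.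

2. Step 7 (silyl migration and triflation). The O-to-C silyl shift may be incomplete, Tf2O may attack the side-chain silyl ether, or the electron-rich aryl–silicon bond may be lost by protodesilylation during the acidic work-up. The fallback leaves at 9 and rejoins at 13 by separating the two events. 9 is silylated (10) and treated with n-BuLi as before, but the phenoxide 11 is quenched with aq. NH4Cl–MeOH and the purified product is 4-[(2R)-3-hydroxy-2-methylpropyl]-3,5-dimethoxy-2-(trimethylsilyl)phenol F3. This is then sulfonylated at the phenol only with PhNTf2 and Et3N in CH2Cl2, a triflyl donor that does not react with the aliphatic alcohol, giving 13.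

3. Step 4 (asymmetric hydrogenation). Face discrimination may be poor, or turnover slow, on the di-ortho-substituted, electron-rich cinnamic acid. The fallback leaves at 2 and rejoins at 8 with auxiliary control.
   - Evans syn-aldol addition of the dibutylboron enolate of (4R)-4-benzyl-3-propionyl-1,3-oxazolidin-2-one (Bu2BOTf, i-Pr2NEt, CH2Cl2, −78 °C) to 2 should give (4R)-4-benzyl-3-[(2R,3R)-3-{4-[(tert-butyldimethylsilyl)oxy]-2,6-dimethoxyphenyl}-3-hydroxy-2-methylpropanoyl]-1,3-oxazolidin-2-one F4.
   - Ionic deoxygenation of the doubly activated benzylic hydroxyl (Et3SiH, CF3CO2H, CH2Cl2, 0 °C) should give (4R)-4-benzyl-3-[(2R)-3-{4-[(tert-butyldimethylsilyl)oxy]-2,6-dimethoxyphenyl}-2-methylpropanoyl]-1,3-oxazolidin-2-one F5.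
   - LiBH4 in wet THF removes the auxiliary to give (2R)-3-{4-[(tert-butyldimethylsilyl)oxy]-2,6-dimethoxyphenyl}-2-methylpropan-1-ol F6.
   - Bu4NF in THF cleaves the aryl silyl ether to give 8.

**Further compounds**
F1 | step 9 | (2R)-3-(3-acetyl-4-hydroxy-2,6-dimethoxyphenyl)-2-methylpropyl acetate | COc1cc(O)c(C(C)=O)c(OC)c1C[C@@H](C)COC(C)=O
F2 | step 9 | (2R)-3-{3-[(2E)-3-(dimethylamino)but-2-enoyl]-4-hydroxy-2,6-dimethoxyphenyl}-2-methylpropyl acetate | COc1cc(O)c(C(=O)/C=C(\C)N(C)C)c(OC)c1C[C@@H](C)COC(C)=O
F3 | step 7 | 4-[(2R)-3-hydroxy-2-methylpropyl]-3,5-dimethoxy-2-(trimethylsilyl)phenol | COc1cc(O)c([Si](C)(C)C)c(OC)c1C[C@@H](C)CO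
F4 | step 4 | (4R)-4-benzyl-3-[(2R,3R)-3-{4-[(tert-butyldimethylsilyl)oxy]-2,6-dimethoxyphenyl}-3-hydroxy-2-methylpropanoyl]-1,3-oxazolidin-2-one | O=C1OC[C@@H](Cc2ccccc2)N1C(=O)[C@H](C)[C@@H](O)c1c(OC)cc(O[Si](C)(C)C(C)(C)C)cc1OC
F5 | step 4 | (4R)-4-benzyl-3-[(2R)-3-{4-[(tert-butyldimethylsilyl)oxy]-2,6-dimethoxyphenyl}-2-methylpropanoyl]-1,3-oxazolidin-2-one | O=C1OC[C@@H](Cc2ccccc2)N1C(=O)[C@H](C)Cc1c(OC)cc(O[Si](C)(C)C(C)(C)C)cc1OC
F6 | step 4 | (2R)-3-{4-[(tert-butyldimethylsilyl)oxy]-2,6-dimethoxyphenyl}-2-methylpropan-1-ol | COc1cc(O[Si](C)(C)C(C)(C)C)cc(OC)c1C[C@@H](C)CO
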